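The dihydropyran ring (O1, C2, C3, C4, C5, C6) carrying ester carbon C11 on C5 is treated as the oxygen-transposed form of a δ-lactone in which O1 is acylated by C11 and C6 sits on C5 as a masked formyl group. Cutting C5–C6 and C4–C8 from that lactone leaves a 5,6-dihydropyran-2-one that already holds the cis C2/C3 pair. The key step joins this pentenolide, the silyl ketene acetal of protected hydroxytyrosyl acetate and trimethyl orthoformate in one flask, makes both bonds and sets C4 anti to the C2/C3 substituents. Opening at C11, closure of O1 on C6 and desilylation finish the synthesis.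

Key step: step 10

Numbering of the target used throughout: O1, C2 (CH3), C3 (hydroxymethyl carbon C10), C4 (arm C8H2–C9O2R), C5 (ester carbon C11), C6. The target is (2S,3R,4S): the C2 methyl and the C3 hydroxymethyl are cis, and the C4 arm is trans to both.

Remarks on the chemistry:
- The α-formyl δ-lactone is the constitutional isomer of the free C11 acid. The methyl ester is the isomer of the α-(methoxymethylene) lactone, so one methanol has to be built in on the way.
- Acetate enolates are C-silylated to a large part by Me3SiCl. The ketene acetal is therefore made as its tert-butyldimethylsilyl (TBS) derivative, and TBSOTf is the promoter.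
- The orthoformate would consume the acetate ketene acetal directly, so it is added only after the Michael stage.
- Once O1 is free it is δ to C9 as well as to C11, and the acetal at C6 is slow to ionise because of the neighbouring ester.
- Hot acidic methanol would therefore expose the arm ester both to methanol and to that hydroxyl. The lactone is opened instead with one equivalent of hydroxide, and the ring is closed under aprotic silyl triflate conditions.
- C2 is taken from the chiral pool and C3 is set by substrate control. No enantioselective addition to acetaldehyde and no geometrically labile allylmetal reagent is needed.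
- Assumption: compound 6 is drawn as the E alkene. Its geometry is immaterial because that alkene terminus is lost in step 6.

Step 1
Reactants: 1 ethyl (S)-3-hydroxybutanoate; 2 allyl bromide
Product: 3 ethyl (2S,3S)-2-allyl-3-hydroxybutanoate
Conditions: LiN(i-Pr)2 (2.2 equiv), THF, −78 → −20 °C; 2 (1.3 equiv), DMPU, −78 → 0 °C
Reagents that add atoms: allyl bromide, C=CCBr
Why: Fráter–Seebach alkylation, in which the chelated lithium alkoxide–enolate dianion is allylated on the face away from the carbinol methyl group, so that target C3 is set anti to the hydroxyl along the ester chain (the relationship that becomes cis in the lactone) while C2 comes unchanged from the chiral pool.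

Step 2
Reactants: 3 ethyl (2S,3S)-2-allyl-3-hydroxybutanoate
Product: 4 (2R,3S)-2-allylbutane-1,3-diol
Conditions: LiAlH4 (1.5 equiv), THF, 0 °C → rt; aqueous work-up
Reagents that add atoms: none
Why: Hydride reduction of the ester to the primary alcohol (future C10) touches neither stereocentre nor the isolated alkene.

Step 3
Reactants: 4 (2R,3S)-2-allylbutane-1,3-diol
Product: 5 (2S,3R)-3-(tert-butyldiphenylsilyloxymethyl)hex-5-en-2-ol
Conditions: TBDPSCl (1.05 equiv), imidazole (2 equiv), CH2Cl2, 0 °C
Reagents that add atoms: tert-butyl(chloro)diphenylsilane, CC(C)(C)[Si](Cl)(c1ccccc1)c1ccccc1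
Why: Silyl ether formation with the very bulky chlorosilane should take the primary hydroxyl and leave the branched secondary one free.

Step 4
Reactants: 5 (2S,3R)-3-(tert-butyldiphenylsilyloxymethyl)hex-5-en-2-ol
Product: 6 (2S,3R,4E)-3-(tert-butyldiphenylsilyloxymethyl)hex-4-en-2-ol
Conditions: second-generation Grubbs catalyst (10 mol %), MeOH, 60 °C
Reagents that add atoms: none
Why: Allyl-to-propenyl isomerisation by the ruthenium hydride that forms from the catalyst in hot methanol, which should stop after one shift because the next one would need insertion beside the branched C3 and abstraction of its tertiary hydrogen.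

Step 5
Reactants: 6 (2S,3R,4E)-3-(tert-butyldiphenylsilyloxymethyl)hex-4-en-2-ol; 7 acryloyl chloride
Product: 8 (2S,3R,4E)-3-(tert-butyldiphenylsilyloxymethyl)hex-4-en-2-yl acrylate
Conditions: 7 (1.5 equiv), i-Pr2NEt (2.5 equiv), DMAP (0.1 equiv), CH2Cl2, 0 °C
Reagents that add atoms: acryloyl chloride, C=CC(=O)Cl
Why: DMAP-catalysed O-acylation forms the O1–C11 bond with retention at C2 because the C–O bond of the carbinol is not touched.

Step 6
Reactants: 8 (2S,3R,4E)-3-(tert-butyldiphenylsilyloxymethyl)hex-4-en-2-yl acrylate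
Product: 9 (5R,6S)-5-(tert-butyldiphenylsilyloxymethyl)-6-methyl-5,6-dihydro-2H-pyran-2-one
Conditions: second-generation Grubbs catalyst (5 mol %), CH2Cl2 (5 mM), reflux
Reagents that add atoms: none
Why: Ring-closing metathesis of the acrylate with the propenyl group closes the six-membered unsaturated lactone with loss of propene and leaves both stereocentres as they are.

Step 7
Reactants: 10 hydroxytyrosol; 11 vinyl acetate
Product: 12 hydroxytyrosyl acetate
Conditions: 11 (5 equiv), Novozym 435 (immobilised Candida antarctica lipase B), t-BuOMe, 40 °C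
Reagents that add atoms: vinyl acetate, C=COC(C)=O
Why: Lipase-catalysed irreversible transesterification acylates only the aliphatic primary hydroxyl because phenols are not substrates of the enzyme, and it brings in carbons C8 and C9.

Step 8
Reactants: 12 hydroxytyrosyl acetate
Product: 13 2-[3,4-bis(tert-butyldimethylsilyloxy)phenyl]ethyl acetate
Conditions: TBSCl (2.4 equiv), imidazole (5 equiv), DMF, rt
Reagents that add atoms: tert-butyl(chloro)dimethylsilane, CC(C)(C)[Si](C)(C)Cl
Why: Standard silylation masks both phenols as aryl silyl ethers that tolerate amide base at −78 °C and silyl triflates and fall to fluoride at the end.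

Step 9
Reactants: 13 2-[3,4-bis(tert-butyldimethylsilyloxy)phenyl]ethyl acetate
Product: 14 1-(tert-butyldimethylsilyloxy)-1-{2-[3,4-bis(tert-butyldimethylsilyloxy)phenyl]ethoxy}ethene
Conditions: LiN(i-Pr)2 (1.1 equiv), THF, −78 °C; TBSCl (1.2 equiv), THF–DMPU, −78 °C → rt; pentane, cold aq NaHCO3; used crude
Reagents that add atoms: tert-butyl(chloro)dimethylsilane, CC(C)(C)[Si](C)(C)Cl
Why: Kinetic deprotonation of the acetate and O-silylation of the lithium enolate with the bulky chlorosilane in a dipolar cosolvent is the established way to acetate ketene acetals free of C-silylated ester, and the TBS derivative survives a quick aqueous wash.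

Step 10
Reactants: 9 (5R,6S)-5-(tert-butyldiphenylsilyloxymethyl)-6-methyl-5,6-dihydro-2H-pyran-2-one; 14 1-(tert-butyldimethylsilyloxy)-1-{2-[3,4-bis(tert-butyldimethylsilyloxy)phenyl]ethoxy}ethene; 15 trimethyl orthoformate
Product: 17 2-[3,4-bis(tert-butyldimethylsilyloxy)phenyl]ethyl [(3S,4S,5R,6S)-5-(tert-butyldiphenylsilyloxymethyl)-3-(dimethoxymethyl)-6-methyl-2-oxotetrahydropyran-4-yl]acetate, via lactone silyl ketene acetal 16 (not isolated)
Conditions: 9, 14 (1.2 equiv), 2,6-di-tert-butyl-4-methylpyridine (0.2 equiv), TBSOTf (0.2 equiv), CH2Cl2, −78 °C; after 9 is consumed 15 (3 equiv), TBSOTf (0.3 equiv), −78 → −40 °C; Et3N quench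
Reagents that add atoms: trimethyl orthoformate, COC(OC)OC
Why: TBSOTf silylates the lactone carbonyl of 9, ketene acetal 14 attacks the resulting allyl-type cation at C4 (Mukaiyama–Michael addition) and its silyl group is passed on as TBSOTf, which leaves lactone ketene acetal 16; only then is 15 added, which TBSOTf ionises to the dimethoxycarbenium ion, and this alkylates 16 at C5. The closest known reaction type is the silyl-triflate-promoted three-component coupling in which the silyl enol ether or ketene acetal born in a Mukaiyama–Michael addition is trapped by an acetal or orthoester. No ring is closed; the two new bonds are C4–C8 and C5–C6. C4 is controlled by the ring, because the C2 methyl and the C3 silyloxymethyl group are cis, so in either half-chair one of them is pseudoaxial on the same face and 14 enters from the other face, anti to both; C5 is controlled by the new arm (the carbenium ion enters trans to it) and is erased in step 12. The step needs 1,4- over 1,2-attack (soft ketene acetal on a silylated lactone), 14 must outrun 16 as nucleophile toward 9 (14 has an unsubstituted CH2 terminus and is in slight excess, whereas 16 is substituted next to a branched carbon), and 14 must not meet the carbenium ion (sequential addition, with excess 15 to absorb any surplus 14). The hindered pyridine removes traces of TfOH so that 16 is not protonated, and the TBDPS and aryl TBS ethers are too hindered to exchange with the orthoformate at this temperature.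

Step 11
Reactants: 17 2-[3,4-bis(tert-butyldimethylsilyloxy)phenyl]ethyl [(3S,4S,5R,6S)-5-(tert-butyldiphenylsilyloxymethyl)-3-(dimethoxymethyl)-6-methyl-2-oxotetrahydropyran-4-yl]acetate
Product: 19 1-methyl 5-{2-[3,4-bis(tert-butyldimethylsilyloxy)phenyl]ethyl} (2S,3S)-3-[(2R,3S)-1-(tert-butyldiphenylsilyloxy)-3-hydroxybutan-2-yl]-2-(dimethoxymethyl)pentanedioate, via potassium carboxylate 18 (not isolated)
Conditions: KOH (1.05 equiv), THF–H2O (4:1), 0 °C; evaporation with toluene below 30 °C; MeI (5 equiv), dry DMF, 0 °C → rt; neutral work-up, used without chromatography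
Reagents that add atoms: potassium hydroxide, [K+].[OH-]; iodomethane, CI
Why: Saponification followed by SN2 alkylation of the carboxylate, which relies on the fact that a δ-lactone (strained, E-configured ester) is attacked by hydroxide orders of magnitude faster than an open-chain ester or an aryl silyl ether, so the single equivalent of base is spent at C11, acyl–oxygen cleavage keeps C2 intact, and the neutral methylation gives the C11 methyl ester without re-lactonisation.

Step 12
Reactants: 19 1-methyl 5-{2-[3,4-bis(tert-butyldimethylsilyloxy)phenyl]ethyl} (2S,3S)-3-[(2R,3S)-1-(tert-butyldiphenylsilyloxy)-3-hydroxybutan-2-yl]-2-(dimethoxymethyl)pentanedioate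
Product: 22 methyl (2S,3R,4S)-4-(2-{2-[3,4-bis(tert-butyldimethylsilyloxy)phenyl]ethoxy}-2-oxoethyl)-3-(tert-butyldiphenylsilyloxymethyl)-2-methyl-3,4-dihydro-2H-pyran-5-carboxylate, via trimethylsilyl ether 20 (not isolated), via cyclic methyl acetal 21 (not isolated)
Conditions: TMSOTf (3 equiv), i-Pr2NEt (4 equiv), CH2Cl2, −78 °C → rt
Reagents that add atoms: none
Why: The silyl triflate/amine pair first silylates the C2 hydroxyl (so that it can attack neither C9 nor C11), then ionises the dimethyl acetal so that the silyl ether oxygen closes on the C6 oxocarbenium ion (6-exo-trig transacetalisation), and a second ionisation with loss of the acidic C5–H gives the conjugated enol ether (silyl-triflate-mediated conversion of acetals into enol ethers), while the hindered TBDPS ether oxygen at C10 should not compete.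

Step 13
Reactants: 22 methyl (2S,3R,4S)-4-(2-{2-[3,4-bis(tert-butyldimethylsilyloxy)phenyl]ethoxy}-2-oxoethyl)-3-(tert-butyldiphenylsilyloxymethyl)-2-methyl-3,4-dihydro-2H-pyran-5-carboxylate
Product: 23 methyl (2S,3R,4S)-4-{2-[2-(3,4-dihydroxyphenyl)ethoxy]-2-oxoethyl}-3-(hydroxymethyl)-2-methyl-3,4-dihydro-2H-pyran-5-carboxylate (CNP0204147.2)
Conditions: Bu4NF (4 equiv), AcOH (4.5 equiv), THF, 0 °C → rt, argon; pH 7 buffer work-up
Reagents that add atoms: none
Why: Fluoride-induced desilylation removes all three silyl groups in one operation, and the acetic acid buffer keeps the phenoxides and the C10 alkoxide protonated so that the catechol is not oxidised and the freed C10 hydroxyl (δ to C9) does not lactonise onto the arm ester.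

Compound list
1 | ethyl (S)-3-hydroxybutanoate | C[C@H](O)CC(=O)OCC | starting material
2 | allyl bromide | C=CCBr | starting material
3 | ethyl (2S,3S)-2-allyl-3-hydroxybutanoate | C[C@H](O)[C@H](CC=C)C(=O)OCC | intermediate
4 | (2R,3S)-2-allylbutane-1,3-diol | C[C@H](O)[C@H](CC=C)CO | intermediate
5 | (2S,3R)-3-(tert-butyldiphenylsilyloxymethyl)hex-5-en-2-ol | C[C@H](O)[C@H](CC=C)CO[Si](c1ccccc1)(c1ccccc1)C(C)(C)C | intermediate
6 | (2S,3R,4E)-3-(tert-butyldiphenylsilyloxymethyl)hex-4-en-2-ol | C[C@H](O)[C@H](/C=C/C)CO[Si](c1ccccc1)(c1ccccc1)C(C)(C)C | intermediate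
7 | acryloyl chloride | C=CC(=O)Cl | starting material
8 | (2S,3R,4E)-3-(tert-butyldiphenylsilyloxymethyl)hex-4-en-2-yl acrylate | C[C@H](OC(=O)C=C)[C@H](/C=C/C)CO[Si](c1ccccc1)(c1ccccc1)C(C)(C)C | intermediate
9 | (5R,6S)-5-(tert-butyldiphenylsilyloxymethyl)-6-methyl-5,6-dihydro-2H-pyran-2-one | C[C@@H]1OC(=O)C=C[C@@H]1CO[Si](c2ccccc2)(c2ccccc2)C(C)(C)C | intermediate
10 | hydroxytyrosol, 2-(3,4-dihydroxyphenyl)ethanol | OCCc1ccc(O)c(O)c1 | starting material
11 | vinyl acetate | C=COC(C)=O | starting material
12 | hydroxytyrosyl acetate, 2-(3,4-dihydroxyphenyl)ethyl acetate | CC(=O)OCCc1ccc(O)c(O)c1 | intermediate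
13 | 2-[3,4-bis(tert-butyldimethylsilyloxy)phenyl]ethyl acetate | CC(=O)OCCc1ccc(O[Si](C)(C)C(C)(C)C)c(O[Si](C)(C)C(C)(C)C)c1 | intermediate
14 | 1-(tert-butyldimethylsilyloxy)-1-{2-[3,4-bis(tert-butyldimethylsilyloxy)phenyl]ethoxy}ethene (TBS ketene acetal of 13) | C=C(O[Si](C)(C)C(C)(C)C)OCCc1ccc(O[Si](C)(C)C(C)(C)C)c(O[Si](C)(C)C(C)(C)C)c1 | intermediate
15 | trimethyl orthoformate | COC(OC)OC | starting material
16 | 2-[3,4-bis(tert-butyldimethylsilyloxy)phenyl]ethyl [(2S,3R,4S)-6-(tert-butyldimethylsilyloxy)-3-(tert-butyldiphenylsilyloxymethyl)-2-methyl-3,4-dihydro-2H-pyran-4-yl]acetate (lactone silyl ketene acetal, not isolated) | C[C@@H]1OC(O[Si](C)(C)C(C)(C)C)=C[C@@H](CC(=O)OCCc2ccc(O[Si](C)(C)C(C)(C)C)c(O[Si](C)(C)C(C)(C)C)c2)[C@@H]1CO[Si](c2ccccc2)(c2ccccc2)C(C)(C)C | intermediate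
17 | 2-[3,4-bis(tert-butyldimethylsilyloxy)phenyl]ethyl [(3S,4S,5R,6S)-5-(tert-butyldiphenylsilyloxymethyl)-3-(dimethoxymethyl)-6-methyl-2-oxotetrahydropyran-4-yl]acetate | C[C@@H]1OC(=O)[C@H](C(OC)OC)[C@@H](CC(=O)OCCc2ccc(O[Si](C)(C)C(C)(C)C)c(O[Si](C)(C)C(C)(C)C)c2)[C@@H]1CO[Si](c2ccccc2)(c2ccccc2)C(C)(C)C | intermediate
18 | potassium salt of the ring-opened hydroxy acid of 17 (C11 carboxylate, free C2 hydroxyl, not isolated) | [K+].[O-]C(=O)[C@H](C(OC)OC)[C@@H](CC(=O)OCCc1ccc(O[Si](C)(C)C(C)(C)C)c(O[Si](C)(C)C(C)(C)C)c1)[C@H](CO[Si](c1ccccc1)(c1ccccc1)C(C)(C)C)[C@H](C)O | intermediate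
19 | 1-methyl 5-{2-[3,4-bis(tert-butyldimethylsilyloxy)phenyl]ethyl} (2S,3S)-3-[(2R,3S)-1-(tert-butyldiphenylsilyloxy)-3-hydroxybutan-2-yl]-2-(dimethoxymethyl)pentanedioate | COC(=O)[C@H](C(OC)OC)[C@@H](CC(=O)OCCc1ccc(O[Si](C)(C)C(C)(C)C)c(O[Si](C)(C)C(C)(C)C)c1)[C@H](CO[Si](c1ccccc1)(c1ccccc1)C(C)(C)C)[C@H](C)O | intermediate
20 | trimethylsilyl ether of 19 at the C2 oxygen (not isolated) | COC(=O)[C@H](C(OC)OC)[C@@H](CC(=O)OCCc1ccc(O[Si](C)(C)C(C)(C)C)c(O[Si](C)(C)C(C)(C)C)c1)[C@H](CO[Si](c1ccccc1)(c1ccccc1)C(C)(C)C)[C@H](C)O[Si](C)(C)C | intermediate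
21 | methyl 2-methoxytetrahydropyran-3-carboxylate form of 22: C6 bears OCH3 (either configuration), C2, C3 and C4 as in the target (not isolated) | COC(=O)[C@@H]1C(OC)O[C@@H](C)[C@@H](CO[Si](c2ccccc2)(c2ccccc2)C(C)(C)C)[C@@H]1CC(=O)OCCc1ccc(O[Si](C)(C)C(C)(C)C)c(O[Si](C)(C)C(C)(C)C)c1 | intermediate
22 | methyl (2S,3R,4S)-4-(2-{2-[3,4-bis(tert-butyldimethylsilyloxy)phenyl]ethoxy}-2-oxoethyl)-3-(tert-butyldiphenylsilyloxymethyl)-2-methyl-3,4-dihydro-2H-pyran-5-carboxylate | COC(=O)C1=CO[C@@H](C)[C@@H](CO[Si](c2ccccc2)(c2ccccc2)C(C)(C)C)[C@@H]1CC(=O)OCCc1ccc(O[Si](C)(C)C(C)(C)C)c(O[Si](C)(C)C(C)(C)C)c1 | intermediate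
23 | methyl (2S,3R,4S)-4-{2-[2-(3,4-dihydroxyphenyl)ethoxy]-2-oxoethyl}-3-(hydroxymethyl)-2-methyl-3,4-dihydro-2H-pyran-5-carboxylate | COC(=O)C1=CO[C@@H](C)[C@@H](CO)[C@@H]1CC(=O)OCCc1ccc(O)c(O)c1 | target

Total step count: 13.
Longest linear sequence: 10 steps (steps 1–6 and 10–13). The ketene acetal branch (steps 7–9) joins at step 10.

Steps most likely to fail

Step 10. Three things may go wrong.
- The silylated lactone may be too weak an electrophile.
- Ketene acetal 16 may add to a second molecule of 9.
- 16 may be protonated before the carbenium ion reaches it.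

The fallback sets out from 9 and comes back at 17. It brings in C8–C9 as an allyl group on copper and attaches the hydroxytyrosyl part afterwards. CH2=CHCH2MgBr, CuBr·SMe2 and Me3SiCl (THF, −78 °C) add to C4 of 9 on the same open face and give the trimethylsilyl ketene acetal F1. With 15 and catalytic TMSOTf (CH2Cl2, −78 °C), F1 gives the 4-allyl acetal lactone F2. Ozonolysis (O3, CH2Cl2, −78 °C; PPh3) leads to aldehyde F3, and Pinnick oxidation (NaClO2, NaH2PO4, 2-methylbut-2-ene, t-BuOH–H2O) leads to acid F4. Reduction of 13 with i-Bu2AlH (CH2Cl2, −78 °C) gives 2-[3,4-bis(tert-butyldimethylsilyloxy)phenyl]ethanol F5. Steglich esterification of F4 with F5 (EDC·HCl, DMAP, CH2Cl2) gives 17.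

Step 11. Hydroxide may also attack the C9 ester or the aryl silyl ethers. The freed C2 hydroxyl, which is δ to C9 as well as to C11, may also displace the hydroxytyrosyl alcohol by lactonisation.

The fallback sets out from 17 and comes back at 22, bypassing steps 11 and 12. It gives up the arm ester on purpose and restores it later. Compound 17 is kept in methanol with camphorsulfonic acid and HC(OMe)3 at 50 °C until both the lactone and the arm ester are methanolysed (acid-catalysed acyl-lactone rearrangement). This gives the cyclic methyl acetal F6 beside recovered alcohol F5. PPTS in toluene at 80 °C then expels methanol and gives dimethyl ester F7. LiOH (1.1 equiv, THF–H2O, 0 °C) should hydrolyse only the C9 ester, because the C11 ester is a vinylogous carbonate and no free hydroxyl is present. The resulting acid F8 is esterified with F5 (EDC·HCl, DMAP) to 22.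

Step 12. Loss of the C5 proton may outrun ring closure and leave an open-chain methoxyacrylate that closes only slowly. The silyl triflate may also begin to exchange the other silyl ethers on long exposure.

The fallback sets out from 19 and comes back at 22. It passes through the free aldehyde level in water instead of through silylated intermediates. Aqueous trifluoroacetic acid in CH2Cl2 at 0 °C hydrolyses the acetal, and the aldehyde is captured by the C2 hydroxyl as lactol F9. MsCl/Et3N (CH2Cl2, 0 °C) dehydrates F9 toward the acidic C5–H to give 22.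

Further compounds
F1 | step 10 | (2S,3R,4S)-4-allyl-3-(tert-butyldiphenylsilyloxymethyl)-2-methyl-6-(trimethylsilyloxy)-3,4-dihydro-2H-pyran | C[C@@H]1OC(O[Si](C)(C)C)=C[C@@H](CC=C)[C@@H]1CO[Si](c2ccccc2)(c2ccccc2)C(C)(C)C
F2 | step 10 | 4-allyl-5-(tert-butyldiphenylsilyloxymethyl)-3-(dimethoxymethyl)-6-methyltetrahydropyran-2-one, ring configuration as in 17 | C[C@@H]1OC(=O)[C@H](C(OC)OC)[C@@H](CC=C)[C@@H]1CO[Si](c2ccccc2)(c2ccccc2)C(C)(C)C
F3 | step 10 | [5-(tert-butyldiphenylsilyloxymethyl)-3-(dimethoxymethyl)-6-methyl-2-oxotetrahydropyran-4-yl]acetaldehyde, ring configuration as in 17 | C[C@@H]1OC(=O)[C@H](C(OC)OC)[C@@H](CC=O)[C@@H]1CO[Si](c2ccccc2)(c2ccccc2)C(C)(C)C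
F4 | step 10 | [5-(tert-butyldiphenylsilyloxymethyl)-3-(dimethoxymethyl)-6-methyl-2-oxotetrahydropyran-4-yl]acetic acid, ring configuration as in 17 | C[C@@H]1OC(=O)[C@H](C(OC)OC)[C@@H](CC(=O)O)[C@@H]1CO[Si](c2ccccc2)(c2ccccc2)C(C)(C)C
F5 | step 10 | 2-[3,4-bis(tert-butyldimethylsilyloxy)phenyl]ethanol | OCCc1ccc(O[Si](C)(C)C(C)(C)C)c(O[Si](C)(C)C(C)(C)C)c1
F6 | step 11 | methyl 5-(tert-butyldiphenylsilyloxymethyl)-2-methoxy-4-(2-methoxy-2-oxoethyl)-6-methyltetrahydropyran-3-carboxylate, target C2, C3 and C4 as in 22, C5 and C6 as mixtures | COC(=O)C1C(OC)O[C@@H](C)[C@@H](CO[Si](c2ccccc2)(c2ccccc2)C(C)(C)C)[C@@H]1CC(=O)OC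
F7 | step 11 | methyl (2S,3R,4S)-3-(tert-butyldiphenylsilyloxymethyl)-4-(2-methoxy-2-oxoethyl)-2-methyl-3,4-dihydro-2H-pyran-5-carboxylate | COC(=O)C1=CO[C@@H](C)[C@@H](CO[Si](c2ccccc2)(c2ccccc2)C(C)(C)C)[C@@H]1CC(=O)OC
F8 | step 11 | [(2S,3R,4S)-3-(tert-butyldiphenylsilyloxymethyl)-5-(methoxycarbonyl)-2-methyl-3,4-dihydro-2H-pyran-4-yl]acetic acid | COC(=O)C1=CO[C@@H](C)[C@@H](CO[Si](c2ccccc2)(c2ccccc2)C(C)(C)C)[C@@H]1CC(=O)O
F9 | step 12 | lactol corresponding to 21 (C6 bears OH instead of OCH3, C5 and C6 as mixtures) | COC(=O)C1C(O)O[C@@H](C)[C@@H](CO[Si](c2ccccc2)(c2ccccc2)C(C)(C)C)[C@@H]1CC(=O)OCCc1ccc(O[Si](C)(C)C(C)(C)C)c(O[Si](C)(C)C(C)(C)C)c1
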